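**Retrosynthetic overview**
- The dienyl side chain is cut at its central C–C bond (Suzuki coupling of an (E)-vinyl iodide), the exocyclic methylene goes back to a ring ketone, and the palmitate sits on the hydroxymethyl arm from the ring-forming step onward.
- The nine-membered ring (formed second) is opened at its Z-alkene by ring-closing metathesis of an allyl carbinol with the linalool-type vinyl carbinol.
- The tetrahydrofuran (formed first) comes from 5-exo opening, with inversion, of a Sharpless epoxide by a primary alcohol; this sets the quaternary C–O centre.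
- The acyclic precursor comes from a trans-γ-lactone whose ring-fusion C–C bond and both ring-fusion stereocentres are made in one intermolecular organocatalytic Michael addition of 3-silyloxypropanal to a nitroalkene.
- The nitroalkene comes from geraniol through Sharpless epoxidation, reductive epoxide opening to (S)-linalool, selective ozonolysis and a Henry reaction.

Assumption: (tributylstannyl)methanol, both diethyl tartrates and both enantiomers of the prolinol silyl ether catalyst are bought; the carbinol carbon made in step 24 is carried as an epimer mixture (oxidised in step 26), so it has no stereo label in the SMILES of 33, 34 and 35.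

**Route**

Step 1
Reactants: 1 geraniol
Product: 2 (2S,3S)-2,3-epoxygeraniol
Conditions: Ti(OiPr)4 (5 mol %), L-(+)-diethyl tartrate (6 mol %), t-BuOOH, 4 Å MS, CH2Cl2, −20 °C
Reagents that add atoms: tert-butyl hydroperoxide, CC(C)(C)OO
Why: Katsuki–Sharpless asymmetric epoxidation touches only the allylic-alcohol olefin and, with the L-tartrate, gives the (2S,3S)-epoxide, which fixes the later tertiary carbinol centre.

Step 2
Reactants: 2 (2S,3S)-2,3-epoxygeraniol
Product: 3 (2R,3S)-2-(iodomethyl)-3-methyl-3-(4-methylpent-3-en-1-yl)oxirane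
Conditions: I2, PPh3, imidazole, Et2O/MeCN, 0 °C
Reagents that add atoms: iodine, [I][I]
Why: Appel-type (Garegg–Samuelsson) iodination replaces only the primary hydroxyl by SN2 and leaves both stereocentres untouched (the C-2 descriptor changes by priority only).

Step 3
Reactants: 3 (2R,3S)-2-(iodomethyl)-3-methyl-3-(4-methylpent-3-en-1-yl)oxirane
Product: 4 (S)-linalool
Conditions: Zn dust, AcOH, EtOH, rt
Reagents that add atoms: none
Why: Zinc-mediated reductive elimination (Boord type) of the β-iodo epoxide opens the oxirane to the transposed tertiary allylic alcohol with retention at the C–O carbon.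

Step 4
Reactants: 4 (S)-linalool
Product: 5 (S)-linalool triethylsilyl ether
Conditions: Et3SiOTf, 2,6-lutidine, CH2Cl2, −78 → 0 °C
Reagents that add atoms: triethylsilyl trifluoromethanesulfonate, CC[Si](CC)(CC)OS(=O)(=O)C(F)(F)F
Why: Silylation with the triflate protects the hindered tertiary alcohol, which would otherwise add to the nitroalkene (oxa-Michael) or form a lactol later.

Step 5
Reactants: 5 (S)-linalool triethylsilyl ether
Product: 6 (4S)-4-methyl-4-(triethylsilyloxy)hex-5-enal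
Conditions: O3, CH2Cl2, −78 °C (Sudan Red 7B end point); then PPh3, −78 °C → rt
Reagents that add atoms: ozone, [O-][O+]=O
Why: In this chemoselective ozonolysis the electron-rich trisubstituted olefin reacts much faster than the hindered vinyl group next to the silyloxy carbon.

Step 6
Reactants: 6 (4S)-4-methyl-4-(triethylsilyloxy)hex-5-enal
Product: 9 (1E,5S)-5-methyl-1-nitro-5-(triethylsilyloxy)hepta-1,6-diene, via nitro alcohol 7 (not isolated), via mesylate 8 (not isolated)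
Conditions: CH3NO2, KOtBu (10 mol %), THF/t-BuOH, 0 °C; then MsCl, Et3N, CH2Cl2, −20 → 0 °C
Reagents that add atoms: nitromethane, C[N+](=O)[O-]
Why: A Henry (nitroaldol) reaction followed by mesylation and E1cB elimination gives the thermodynamically favoured (E)-nitroalkene, the Michael acceptor.

Step 7
Reactants: 10 propane-1,3-diol
Product: 11 3-(tert-butyldiphenylsilyloxy)propan-1-ol
Conditions: NaH (1 equiv), THF, 0 °C → rt; then t-BuPh2SiCl
Reagents that add atoms: tert-butyl(chloro)diphenylsilane, CC(C)(C)[Si](Cl)(c1ccccc1)c1ccccc1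
Why: Monosilylation through the sparingly soluble monosodium alkoxide (Williamson-type O-silylation) gives the mono-ether cleanly.

Step 8
Reactants: 11 3-(tert-butyldiphenylsilyloxy)propan-1-ol
Product: 12 3-(tert-butyldiphenylsilyloxy)propanal
Conditions: Dess–Martin periodinane, CH2Cl2, rt
Reagents that add atoms: none
Why: Dess–Martin oxidation stops at the aldehyde under neutral conditions that do not eliminate the β-silyloxy group.

Step 9
Reactants: 9 (1E,5S)-5-methyl-1-nitro-5-(triethylsilyloxy)hepta-1,6-diene; 12 3-(tert-butyldiphenylsilyloxy)propanal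
Product: 14 (2S,3S,6S)-2-[(tert-butyldiphenylsilyloxy)methyl]-6-methyl-3-(nitromethyl)-6-(triethylsilyloxy)oct-7-en-1-ol, via nitro aldehyde 13 (not isolated)
Conditions: 12 (2.5 equiv), (R)-2-[diphenyl(trimethylsilyloxy)methyl]pyrrolidine (10 mol %), 4-nitrophenol (20 mol %), toluene, 0 °C → rt; then MeOH, NaBH4, 0 °C
Reagents that add atoms: none
Why: In this Hayashi–Jørgensen enamine Michael addition the face-shielded anti-enamine of 12 attacks the (E)-nitroalkene through the acyclic synclinal transition state, so the catalyst sets both new centres as the syn adduct (trans in the later ring) while joining the two fragments, and in-situ borohydride reduction stops epimerisation of the aldehyde.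

Step 10
Reactants: 14 (2S,3S,6S)-2-[(tert-butyldiphenylsilyloxy)methyl]-6-methyl-3-(nitromethyl)-6-(triethylsilyloxy)oct-7-en-1-ol
Product: 16 (3S,4S)-4-[(tert-butyldiphenylsilyloxy)methyl]-3-[(3S)-3-methyl-3-(triethylsilyloxy)pent-4-en-1-yl]oxolan-2-one, via hydroxy acid 15 (not isolated)
Conditions: NaNO2, AcOH, DMSO, 35 °C
Reagents that add atoms: water, O
Why: A Nef-type oxidation of the primary nitro group (nitrolic acid, then nitrile oxide, then acid) is followed by spontaneous lactonisation onto the free primary alcohol, giving the trans-lactone without touching either stereocentre.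

Step 11
Reactants: 16 (3S,4S)-4-[(tert-butyldiphenylsilyloxy)methyl]-3-[(3S)-3-methyl-3-(triethylsilyloxy)pent-4-en-1-yl]oxolan-2-one
Product: 17 (2S,3S)-3-[(tert-butyldiphenylsilyloxy)methyl]-4-hydroxy-N-methoxy-N-methyl-2-[(3S)-3-methyl-3-(triethylsilyloxy)pent-4-en-1-yl]butanamide
Conditions: MeNH(OMe)·HCl, Me3Al, CH2Cl2, 0 °C → rt
Reagents that add atoms: N,O-dimethylhydroxylamine hydrochloride, CNOC.Cl
Why: Weinreb aminolysis of the lactone by the aluminium amide opens the ring under non-epimerising conditions and frees the primary alcohol.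

Step 12
Reactants: 17 (2S,3S)-3-[(tert-butyldiphenylsilyloxy)methyl]-4-hydroxy-N-methoxy-N-methyl-2-[(3S)-3-methyl-3-(triethylsilyloxy)pent-4-en-1-yl]butanamide
Product: 18 (2S,3S)-3-[(tert-butyldiphenylsilyloxy)methyl]-N-methoxy-N-methyl-2-[(3S)-3-methyl-3-(triethylsilyloxy)pent-4-en-1-yl]-4-(triethylsilyloxy)butanamide
Conditions: Et3SiCl, imidazole, CH2Cl2, 0 °C
Reagents that add atoms: chlorotriethylsilane, CC[Si](Cl)(CC)CC
Why: Silylation stops relactonisation and keeps the two CH2O arms on C-3 different (primary triethylsilyl ether for the later ring oxygen, tert-butyldiphenylsilyl ether for the later aldehyde), which is what keeps that centre defined.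

Step 13
Reactants: 19 (tributylstannyl)methanol
Product: 20 tributyl[(4-methoxybenzyloxy)methyl]stannane
Conditions: NaH, THF/DMF, 0 °C; 4-methoxybenzyl chloride, Bu4NI (cat.), rt
Reagents that add atoms: 4-methoxybenzyl chloride, COc1ccc(CCl)cc1
Why: Williamson etherification gives the precursor of an α-alkoxymethyl anion.

Step 14
Reactants: 18 (2S,3S)-3-[(tert-butyldiphenylsilyloxy)methyl]-N-methoxy-N-methyl-2-[(3S)-3-methyl-3-(triethylsilyloxy)pent-4-en-1-yl]-4-(triethylsilyloxy)butanamide; 20 tributyl[(4-methoxybenzyloxy)methyl]stannane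
Product: 22 (3S,4S)-4-[(tert-butyldiphenylsilyloxy)methyl]-1-(4-methoxybenzyloxy)-3-[(3S)-3-methyl-3-(triethylsilyloxy)pent-4-en-1-yl]-5-(triethylsilyloxy)pentan-2-one, via organolithium 21 (not isolated)
Conditions: 20, n-BuLi, THF, −78 °C; then 18, −78 °C; aqueous work-up
Reagents that add atoms: none
Why: Tin–lithium exchange gives the alkoxymethyllithium, which adds once to the Weinreb amide (stable chelated tetrahedral intermediate) to give the ketone at a temperature that does not epimerise the α-centre.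

Step 15
Reactants: 22 (3S,4S)-4-[(tert-butyldiphenylsilyloxy)methyl]-1-(4-methoxybenzyloxy)-3-[(3S)-3-methyl-3-(triethylsilyloxy)pent-4-en-1-yl]-5-(triethylsilyloxy)pentan-2-one
Product: 23 (3S,4S)-4-[(tert-butyldiphenylsilyloxy)methyl]-1-(4-methoxybenzyloxy)-2-methylidene-3-[(3S)-3-methyl-3-(triethylsilyloxy)pent-4-en-1-yl]-5-(triethylsilyloxy)pentane
Conditions: Cp2TiMe2, toluene, 65 °C
Reagents that add atoms: dimethyltitanocene, C[Ti](C)(C1C=CC=C1)C1C=CC=C1
Why: Petasis methylenation is non-basic, so the hindered α-branched ketone becomes the 1,1-disubstituted alkene without epimerisation.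

Step 16
Reactants: 23 (3S,4S)-4-[(tert-butyldiphenylsilyloxy)methyl]-1-(4-methoxybenzyloxy)-2-methylidene-3-[(3S)-3-methyl-3-(triethylsilyloxy)pent-4-en-1-yl]-5-(triethylsilyloxy)pentane
Product: 24 (3S,4S)-4-[(tert-butyldiphenylsilyloxy)methyl]-2-methylidene-3-[(3S)-3-methyl-3-(triethylsilyloxy)pent-4-en-1-yl]-5-(triethylsilyloxy)pentan-1-ol
Conditions: DDQ, CH2Cl2/pH 7 buffer, 0 °C
Reagents that add atoms: none
Why: Oxidative cleavage of the 4-methoxybenzyl ether frees only the allylic alcohol needed to direct the epoxidation, the silyl ethers being inert.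

Step 17
Reactants: 24 (3S,4S)-4-[(tert-butyldiphenylsilyloxy)methyl]-2-methylidene-3-[(3S)-3-methyl-3-(triethylsilyloxy)pent-4-en-1-yl]-5-(triethylsilyloxy)pentan-1-ol
Product: 25 {(2R)-2-[(2S,3S,6S)-2-[(tert-butyldiphenylsilyloxy)methyl]-6-methyl-1,6-bis(triethylsilyloxy)oct-7-en-3-yl]oxiran-2-yl}methanol
Conditions: Ti(OiPr)4 (20 mol %), D-(−)-diethyl tartrate (24 mol %), t-BuOOH, 4 Å MS, CH2Cl2, −25 °C
Reagents that add atoms: tert-butyl hydroperoxide, CC(C)(C)OO
Why: Katsuki–Sharpless asymmetric epoxidation of the 2-substituted allylic alcohol is reagent-controlled (D-tartrate gives the (2R)-oxirane) and leaves the non-allylic vinyl group alone, so the later quaternary centre is set here.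

Step 18
Reactants: 25 {(2R)-2-[(2S,3S,6S)-2-[(tert-butyldiphenylsilyloxy)methyl]-6-methyl-1,6-bis(triethylsilyloxy)oct-7-en-3-yl]oxiran-2-yl}methanol
Product: 26 (2S)-2-[(2S,3S,6S)-2-[(tert-butyldiphenylsilyloxy)methyl]-6-methyl-1,6-bis(triethylsilyloxy)oct-7-en-3-yl]oxirane-2-carbaldehyde
Conditions: Dess–Martin periodinane, pyridine, CH2Cl2, 0 °C → rt
Reagents that add atoms: none
Why: Dess–Martin oxidation gives an epoxy aldehyde with no α-hydrogen, so it cannot epimerise (the descriptor changes by priority only).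

Step 19
Reactants: 26 (2S)-2-[(2S,3S,6S)-2-[(tert-butyldiphenylsilyloxy)methyl]-6-methyl-1,6-bis(triethylsilyloxy)oct-7-en-3-yl]oxirane-2-carbaldehyde
Product: 27 (2R)-2-[(E)-2-iodoethenyl]-2-[(2S,3S,6S)-2-[(tert-butyldiphenylsilyloxy)methyl]-6-methyl-1,6-bis(triethylsilyloxy)oct-7-en-3-yl]oxirane
Conditions: CrCl2, CHI3, THF/1,4-dioxane, 0 °C → rt
Reagents that add atoms: iodoform, IC(I)I
Why: Takai olefination gives the (E)-vinyl iodide, which marks this carbon as the future dienyl arm and makes the oxirane carbon allylic for the next step.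

Step 20
Reactants: 27 (2R)-2-[(E)-2-iodoethenyl]-2-[(2S,3S,6S)-2-[(tert-butyldiphenylsilyloxy)methyl]-6-methyl-1,6-bis(triethylsilyloxy)oct-7-en-3-yl]oxirane
Product: 29 [(2S,3S,4S)-4-[(tert-butyldiphenylsilyloxy)methyl]-2-[(E)-2-iodoethenyl]-3-[(3S)-3-methyl-3-(triethylsilyloxy)pent-4-en-1-yl]oxolan-2-yl]methanol, via hydroxy epoxide 28 (not isolated)
Conditions: PPTS (20 mol %), MeOH/CH2Cl2, 0 °C; then CSA (10 mol %), CH2Cl2, 0 °C
Reagents that add atoms: none
Why: Selective methanolysis of the primary triethylsilyl ether frees the alcohol, which opens the epoxide by acid-catalysed 5-exo attack at the tertiary allylic carbon with inversion (intramolecular SN2), so the quaternary ring centre is set and the oxirane CH2 becomes the hydroxymethyl arm cis to the C-3 chain.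

Step 21
Reactants: 29 [(2S,3S,4S)-4-[(tert-butyldiphenylsilyloxy)methyl]-2-[(E)-2-iodoethenyl]-3-[(3S)-3-methyl-3-(triethylsilyloxy)pent-4-en-1-yl]oxolan-2-yl]methanol
Product: 30 [(2S,3S,4S)-4-[(tert-butyldiphenylsilyloxy)methyl]-2-[(E)-2-iodoethenyl]-3-[(3S)-3-methyl-3-(triethylsilyloxy)pent-4-en-1-yl]oxolan-2-yl]methyl hexadecanoate
Conditions: palmitoyl chloride, pyridine, DMAP (cat.), CH2Cl2, 0 °C → rt
Reagents that add atoms: hexadecanoyl chloride, CCCCCCCCCCCCCCCC(=O)Cl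
Why: DMAP-catalysed acylation of the only free hydroxyl installs the palmitate, which also protects this arm for the rest of the route.

Step 22
Reactants: 30 [(2S,3S,4S)-4-[(tert-butyldiphenylsilyloxy)methyl]-2-[(E)-2-iodoethenyl]-3-[(3S)-3-methyl-3-(triethylsilyloxy)pent-4-en-1-yl]oxolan-2-yl]methyl hexadecanoate
Product: 31 [(2S,3S,4R)-4-(hydroxymethyl)-3-[(3S)-3-hydroxy-3-methylpent-4-en-1-yl]-2-[(E)-2-iodoethenyl]oxolan-2-yl]methyl hexadecanoate
Conditions: Bu4NF, AcOH, THF, 0 °C → rt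
Reagents that add atoms: none
Why: Acetic-acid-buffered fluoride desilylation removes both silyl ethers while the ester and vinyl iodide survive (the C-4 descriptor changes by priority only).

Step 23
Reactants: 31 [(2S,3S,4R)-4-(hydroxymethyl)-3-[(3S)-3-hydroxy-3-methylpent-4-en-1-yl]-2-[(E)-2-iodoethenyl]oxolan-2-yl]methyl hexadecanoate
Product: 32 [(2S,3S,4S)-4-formyl-3-[(3S)-3-hydroxy-3-methylpent-4-en-1-yl]-2-[(E)-2-iodoethenyl]oxolan-2-yl]methyl hexadecanoate
Conditions: Dess–Martin periodinane, pyridine, CH2Cl2, 0 °C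
Reagents that add atoms: none
Why: Dess–Martin oxidation converts the primary alcohol only (the tertiary one is inert) under buffered conditions that do not epimerise the ring-bound aldehyde.

Step 24
Reactants: 32 [(2S,3S,4S)-4-formyl-3-[(3S)-3-hydroxy-3-methylpent-4-en-1-yl]-2-[(E)-2-iodoethenyl]oxolan-2-yl]methyl hexadecanoate
Product: 34 [(2S,3S,4S)-4-(1-hydroxybut-3-en-1-yl)-3-[(3S)-3-hydroxy-3-methylpent-4-en-1-yl]-2-[(E)-2-iodoethenyl]oxolan-2-yl]methyl hexadecanoate (carbinol epimers), via borate 33 (not isolated)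
Conditions: allylB(pin), CH2Cl2, rt; then aq. NaHCO3
Reagents that add atoms: allylboronic acid pinacol ester, C=CCB1OC(C)(C)C(C)(C)O1
Why: Allylboration through a closed six-membered transition state adds to the aldehyde only (not the ester), and the new carbinol centre is left uncontrolled because it is oxidised two steps later.

Step 25
Reactants: 34 [(2S,3S,4S)-4-(1-hydroxybut-3-en-1-yl)-3-[(3S)-3-hydroxy-3-methylpent-4-en-1-yl]-2-[(E)-2-iodoethenyl]oxolan-2-yl]methyl hexadecanoate (carbinol epimers)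
Product: 35 [(1S,3aS,6Z,8S,10aS)-4,8-dihydroxy-1-[(E)-2-iodoethenyl]-8-methyl-3,3a,4,5,8,9,10,10a-octahydro-1H-cyclonona[c]furan-1-yl]methyl hexadecanoate (C-4 epimers)
Conditions: second-generation Grubbs catalyst (H2IMes)(PCy3)Cl2Ru=CHPh (15 mol %), CH2Cl2 (1 mM), 40 °C
Reagents that add atoms: none
Why: Ring-closing metathesis of the two terminal olefins, pre-organised by the trans-disubstituted tetrahydrofuran and helped by the free allylic hydroxyl, closes the nine-membered ring, whose strain allows only the Z-alkene.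

Step 26
Reactants: 35 [(1S,3aS,6Z,8S,10aS)-4,8-dihydroxy-1-[(E)-2-iodoethenyl]-8-methyl-3,3a,4,5,8,9,10,10a-octahydro-1H-cyclonona[c]furan-1-yl]methyl hexadecanoate (C-4 epimers)
Product: 36 [(1S,3aS,6Z,8S,10aS)-8-hydroxy-1-[(E)-2-iodoethenyl]-8-methyl-4-oxo-3,3a,4,5,8,9,10,10a-octahydro-1H-cyclonona[c]furan-1-yl]methyl hexadecanoate
Conditions: Dess–Martin periodinane, pyridine, CH2Cl2, 0 °C
Reagents that add atoms: none
Why: Dess–Martin oxidation converges both carbinol epimers on one β,γ-unsaturated ketone under buffered conditions that avoid conjugation.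

Step 27
Reactants: 36 [(1S,3aS,6Z,8S,10aS)-8-hydroxy-1-[(E)-2-iodoethenyl]-8-methyl-4-oxo-3,3a,4,5,8,9,10,10a-octahydro-1H-cyclonona[c]furan-1-yl]methyl hexadecanoate
Product: 37 [(1S,3aR,6Z,8S,10aS)-8-hydroxy-1-[(E)-2-iodoethenyl]-8-methyl-4-methylidene-3,3a,4,5,8,9,10,10a-octahydro-1H-cyclonona[c]furan-1-yl]methyl hexadecanoate
Conditions: Zn, CH2Br2, TiCl4 (Lombardo reagent, pre-formed in THF), CH2Cl2, 0 °C → rt
Reagents that add atoms: dibromomethane, BrCBr
Why: Takai–Lombardo methylenation is non-basic and ketone-selective, so the enolisable ketone becomes the exocyclic methylene without epimerisation, conjugation or attack on the ester.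

Step 28
Reactants: 37 [(1S,3aR,6Z,8S,10aS)-8-hydroxy-1-[(E)-2-iodoethenyl]-8-methyl-4-methylidene-3,3a,4,5,8,9,10,10a-octahydro-1H-cyclonona[c]furan-1-yl]methyl hexadecanoate
Product: 38 target, [(1R,3aR,6Z,8S,10aS)-8-hydroxy-8-methyl-4-methylidene-1-[(1E)-4-methylpenta-1,3-dien-1-yl]-3,3a,4,5,8,9,10,10a-octahydro-1H-cyclonona[c]furan-1-yl]methyl hexadecanoate
Conditions: 4,4,5,5-tetramethyl-2-(2-methylprop-1-en-1-yl)-1,3,2-dioxaborolane, Pd(dppf)Cl2 (5 mol %), K3PO4, THF/H2O, 40 °C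
Reagents that add atoms: 4,4,5,5-tetramethyl-2-(2-methylprop-1-en-1-yl)-1,3,2-dioxaborolane, CC(C)=CB1OC(C)(C)C(C)(C)O1
Why: Suzuki–Miyaura coupling of the (E)-vinyl iodide proceeds with retention of geometry under mild base that spares the ester, completing the (E)-diene (the C-1 descriptor changes by priority only).

**Compound list**

1 | geraniol | CC(C)=CCC/C(C)=C/CO | starting material
2 | (2S,3S)-2,3-epoxygeraniol | CC(C)=CCC[C@]1(C)O[C@H]1CO | intermediate
3 | (2R,3S)-2-(iodomethyl)-3-methyl-3-(4-methylpent-3-en-1-yl)oxirane | CC(C)=CCC[C@]1(C)O[C@H]1CI | intermediate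
4 | (S)-linalool | C=C[C@@](C)(O)CCC=C(C)C | intermediate
5 | (S)-linalool triethylsilyl ether | C=C[C@@](C)(O[Si](CC)(CC)CC)CCC=C(C)C | intermediate
6 | (4S)-4-methyl-4-(triethylsilyloxy)hex-5-enal | C=C[C@@](C)(O[Si](CC)(CC)CC)CCC=O | intermediate
7 | (5S)-5-methyl-1-nitro-5-(triethylsilyloxy)hept-6-en-2-ol (C-2 epimers) | C=C[C@@](C)(O[Si](CC)(CC)CC)CCC(O)C[N+](=O)[O-] | intermediate
8 | (5S)-5-methyl-1-nitro-5-(triethylsilyloxy)hept-6-en-2-yl methanesulfonate (C-2 epimers) | C=C[C@@](C)(O[Si](CC)(CC)CC)CCC(OS(C)(=O)=O)C[N+](=O)[O-] | intermediate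
9 | (1E,5S)-5-methyl-1-nitro-5-(triethylsilyloxy)hepta-1,6-diene | C=C[C@@](C)(O[Si](CC)(CC)CC)CC/C=C/[N+](=O)[O-] | intermediate
10 | propane-1,3-diol | OCCCO | starting material
11 | 3-(tert-butyldiphenylsilyloxy)propan-1-ol | OCCCO[Si](c1ccccc1)(c1ccccc1)C(C)(C)C | intermediate
12 | 3-(tert-butyldiphenylsilyloxy)propanal | O=CCCO[Si](c1ccccc1)(c1ccccc1)C(C)(C)C | intermediate
13 | (2R,3S,6S)-2-[(tert-butyldiphenylsilyloxy)methyl]-6-methyl-3-(nitromethyl)-6-(triethylsilyloxy)oct-7-enal | C=C[C@@](C)(O[Si](CC)(CC)CC)CC[C@H](C[N+](=O)[O-])[C@H](CO[Si](c1ccccc1)(c1ccccc1)C(C)(C)C)C=O | intermediate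
14 | (2S,3S,6S)-2-[(tert-butyldiphenylsilyloxy)methyl]-6-methyl-3-(nitromethyl)-6-(triethylsilyloxy)oct-7-en-1-ol | C=C[C@@](C)(O[Si](CC)(CC)CC)CC[C@H](C[N+](=O)[O-])[C@H](CO[Si](c1ccccc1)(c1ccccc1)C(C)(C)C)CO | intermediate
15 | (2S,3S)-3-[(tert-butyldiphenylsilyloxy)methyl]-4-hydroxy-2-[(3S)-3-methyl-3-(triethylsilyloxy)pent-4-en-1-yl]butanoic acid | C=C[C@@](C)(O[Si](CC)(CC)CC)CC[C@H](C(=O)O)[C@H](CO[Si](c1ccccc1)(c1ccccc1)C(C)(C)C)CO | intermediate
16 | (3S,4S)-4-[(tert-butyldiphenylsilyloxy)methyl]-3-[(3S)-3-methyl-3-(triethylsilyloxy)pent-4-en-1-yl]oxolan-2-one (trans) | C=C[C@@](C)(O[Si](CC)(CC)CC)CC[C@@H]1C(=O)OC[C@H]1CO[Si](c1ccccc1)(c1ccccc1)C(C)(C)C | intermediate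
17 | (2S,3S)-3-[(tert-butyldiphenylsilyloxy)methyl]-4-hydroxy-N-methoxy-N-methyl-2-[(3S)-3-methyl-3-(triethylsilyloxy)pent-4-en-1-yl]butanamide | C=C[C@@](C)(O[Si](CC)(CC)CC)CC[C@H](C(=O)N(C)OC)[C@H](CO[Si](c1ccccc1)(c1ccccc1)C(C)(C)C)CO | intermediate
18 | (2S,3S)-3-[(tert-butyldiphenylsilyloxy)methyl]-N-methoxy-N-methyl-2-[(3S)-3-methyl-3-(triethylsilyloxy)pent-4-en-1-yl]-4-(triethylsilyloxy)butanamide | C=C[C@@](C)(O[Si](CC)(CC)CC)CC[C@H](C(=O)N(C)OC)[C@H](CO[Si](c1ccccc1)(c1ccccc1)C(C)(C)C)CO[Si](CC)(CC)CC | intermediate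
19 | (tributylstannyl)methanol | CCCC[Sn](CCCC)(CCCC)CO | starting material
20 | tributyl[(4-methoxybenzyloxy)methyl]stannane | CCCC[Sn](CCCC)(CCCC)COCc1ccc(OC)cc1 | intermediate
21 | [(4-methoxybenzyloxy)methyl]lithium | [Li]COCc1ccc(OC)cc1 | intermediate
22 | (3S,4S)-4-[(tert-butyldiphenylsilyloxy)methyl]-1-(4-methoxybenzyloxy)-3-[(3S)-3-methyl-3-(triethylsilyloxy)pent-4-en-1-yl]-5-(triethylsilyloxy)pentan-2-one | C=C[C@@](C)(O[Si](CC)(CC)CC)CC[C@H](C(=O)COCc1ccc(OC)cc1)[C@H](CO[Si](c1ccccc1)(c1ccccc1)C(C)(C)C)CO[Si](CC)(CC)CC | intermediate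
23 | (3S,4S)-4-[(tert-butyldiphenylsilyloxy)methyl]-1-(4-methoxybenzyloxy)-2-methylidene-3-[(3S)-3-methyl-3-(triethylsilyloxy)pent-4-en-1-yl]-5-(triethylsilyloxy)pentane | C=C[C@@](C)(O[Si](CC)(CC)CC)CC[C@H](C(=C)COCc1ccc(OC)cc1)[C@H](CO[Si](c1ccccc1)(c1ccccc1)C(C)(C)C)CO[Si](CC)(CC)CC | intermediate
24 | (3S,4S)-4-[(tert-butyldiphenylsilyloxy)methyl]-2-methylidene-3-[(3S)-3-methyl-3-(triethylsilyloxy)pent-4-en-1-yl]-5-(triethylsilyloxy)pentan-1-ol | C=C[C@@](C)(O[Si](CC)(CC)CC)CC[C@H](C(=C)CO)[C@H](CO[Si](c1ccccc1)(c1ccccc1)C(C)(C)C)CO[Si](CC)(CC)CC | intermediate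
25 | {(2R)-2-[(2S,3S,6S)-2-[(tert-butyldiphenylsilyloxy)methyl]-6-methyl-1,6-bis(triethylsilyloxy)oct-7-en-3-yl]oxiran-2-yl}methanol | C=C[C@@](C)(O[Si](CC)(CC)CC)CC[C@H]([C@@]1(CO)CO1)[C@H](CO[Si](c1ccccc1)(c1ccccc1)C(C)(C)C)CO[Si](CC)(CC)CC | intermediate
26 | (2S)-2-[(2S,3S,6S)-2-[(tert-butyldiphenylsilyloxy)methyl]-6-methyl-1,6-bis(triethylsilyloxy)oct-7-en-3-yl]oxirane-2-carbaldehyde | C=C[C@@](C)(O[Si](CC)(CC)CC)CC[C@H]([C@@]1(C=O)CO1)[C@H](CO[Si](c1ccccc1)(c1ccccc1)C(C)(C)C)CO[Si](CC)(CC)CC | intermediate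
27 | (2R)-2-[(E)-2-iodoethenyl]-2-[(2S,3S,6S)-2-[(tert-butyldiphenylsilyloxy)methyl]-6-methyl-1,6-bis(triethylsilyloxy)oct-7-en-3-yl]oxirane | C=C[C@@](C)(O[Si](CC)(CC)CC)CC[C@H]([C@@]1(/C=C/I)CO1)[C@H](CO[Si](c1ccccc1)(c1ccccc1)C(C)(C)C)CO[Si](CC)(CC)CC | intermediate
28 | (2S,3S,6S)-2-[(tert-butyldiphenylsilyloxy)methyl]-3-[(2R)-2-[(E)-2-iodoethenyl]oxiran-2-yl]-6-methyl-6-(triethylsilyloxy)oct-7-en-1-ol | C=C[C@@](C)(O[Si](CC)(CC)CC)CC[C@H]([C@@]1(/C=C/I)CO1)[C@H](CO[Si](c1ccccc1)(c1ccccc1)C(C)(C)C)CO | intermediate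
29 | [(2S,3S,4S)-4-[(tert-butyldiphenylsilyloxy)methyl]-2-[(E)-2-iodoethenyl]-3-[(3S)-3-methyl-3-(triethylsilyloxy)pent-4-en-1-yl]oxolan-2-yl]methanol | C=C[C@@](C)(O[Si](CC)(CC)CC)CC[C@H]1[C@H](CO[Si](c2ccccc2)(c2ccccc2)C(C)(C)C)CO[C@@]1(/C=C/I)CO | intermediate
30 | [(2S,3S,4S)-4-[(tert-butyldiphenylsilyloxy)methyl]-2-[(E)-2-iodoethenyl]-3-[(3S)-3-methyl-3-(triethylsilyloxy)pent-4-en-1-yl]oxolan-2-yl]methyl hexadecanoate | C=C[C@@](C)(O[Si](CC)(CC)CC)CC[C@H]1[C@H](CO[Si](c2ccccc2)(c2ccccc2)C(C)(C)C)CO[C@@]1(/C=C/I)COC(=O)CCCCCCCCCCCCCCC | intermediate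
31 | [(2S,3S,4R)-4-(hydroxymethyl)-3-[(3S)-3-hydroxy-3-methylpent-4-en-1-yl]-2-[(E)-2-iodoethenyl]oxolan-2-yl]methyl hexadecanoate | C=C[C@@](C)(O)CC[C@H]1[C@H](CO)CO[C@@]1(/C=C/I)COC(=O)CCCCCCCCCCCCCCC | intermediate
32 | [(2S,3S,4S)-4-formyl-3-[(3S)-3-hydroxy-3-methylpent-4-en-1-yl]-2-[(E)-2-iodoethenyl]oxolan-2-yl]methyl hexadecanoate | C=C[C@@](C)(O)CC[C@H]1[C@H](C=O)CO[C@@]1(/C=C/I)COC(=O)CCCCCCCCCCCCCCC | intermediate
33 | pinacol borate of 34 (carbinol epimers) | C=C[C@@](C)(O)CC[C@H]1[C@H](C(CC=C)OB2OC(C)(C)C(C)(C)O2)CO[C@@]1(/C=C/I)COC(=O)CCCCCCCCCCCCCCC | intermediate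
34 | [(2S,3S,4S)-4-(1-hydroxybut-3-en-1-yl)-3-[(3S)-3-hydroxy-3-methylpent-4-en-1-yl]-2-[(E)-2-iodoethenyl]oxolan-2-yl]methyl hexadecanoate (carbinol epimers) | C=C[C@@](C)(O)CC[C@H]1[C@H](C(O)CC=C)CO[C@@]1(/C=C/I)COC(=O)CCCCCCCCCCCCCCC | intermediate
35 | [(1S,3aS,6Z,8S,10aS)-4,8-dihydroxy-1-[(E)-2-iodoethenyl]-8-methyl-3,3a,4,5,8,9,10,10a-octahydro-1H-cyclonona[c]furan-1-yl]methyl hexadecanoate (C-4 epimers) | OC1C/C=C\[C@@](C)(O)CC[C@H]2[C@H]1CO[C@@]2(/C=C/I)COC(=O)CCCCCCCCCCCCCCC | intermediate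
36 | [(1S,3aS,6Z,8S,10aS)-8-hydroxy-1-[(E)-2-iodoethenyl]-8-methyl-4-oxo-3,3a,4,5,8,9,10,10a-octahydro-1H-cyclonona[c]furan-1-yl]methyl hexadecanoate | O=C1C/C=C\[C@@](C)(O)CC[C@H]2[C@H]1CO[C@@]2(/C=C/I)COC(=O)CCCCCCCCCCCCCCC | intermediate
37 | [(1S,3aR,6Z,8S,10aS)-8-hydroxy-1-[(E)-2-iodoethenyl]-8-methyl-4-methylidene-3,3a,4,5,8,9,10,10a-octahydro-1H-cyclonona[c]furan-1-yl]methyl hexadecanoate | C=C1C/C=C\[C@@](C)(O)CC[C@H]2[C@H]1CO[C@@]2(/C=C/I)COC(=O)CCCCCCCCCCCCCCC | intermediate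
38 | [(1R,3aR,6Z,8S,10aS)-8-hydroxy-8-methyl-4-methylidene-1-[(1E)-4-methylpenta-1,3-dien-1-yl]-3,3a,4,5,8,9,10,10a-octahydro-1H-cyclonona[c]furan-1-yl]methyl hexadecanoate | C=C1C/C=C\[C@@](C)(O)CC[C@H]2[C@H]1CO[C@@]2(/C=C/C=C(C)C)COC(=O)CCCCCCCCCCCCCCC | target

**Totals and risks**

Total step count: 28. Longest linear sequence: 25 steps (geraniol through steps 1–6, 9–12 and 14–28).

The three steps most likely to fail:

Step 9 (Michael addition). The β-silyloxy aldehyde 12 may lose silanolate from its enamine or react with poor diastereoselectivity. The fallback brings in the oxygenated carbon after the Michael step; it sets out from nitroalkene 9 and comes back at nitro alcohol 14. Acetaldehyde is added to 9 with the same (R)-configured prolinol silyl ether (enamine Michael addition) to give (3S,6S)-6-methyl-3-(nitromethyl)-6-(triethylsilyloxy)oct-7-enal F1. Organocatalytic α-hydroxymethylation of this aldehyde with aqueous formaldehyde and the (S)-configured catalyst then gives (2R,3S,6S)-2-(hydroxymethyl)-6-methyl-3-(nitromethyl)-6-(triethylsilyloxy)oct-7-enal F2. Silylation (t-BuPh2SiCl, imidazole) gives aldehyde 13, which NaBH4 reduces to 14.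

Step 19 (Takai olefination of the epoxy aldehyde). The chromium salts may open the oxirane or give poor E-selectivity. The fallback makes the vinyl iodide from an alkyne after ring closure; it sets out from epoxy aldehyde 26 and comes back at palmitate 30. Seyferth–Gilbert homologation with dimethyl (1-diazo-2-oxopropyl)phosphonate (K2CO3, MeOH) gives (2R)-2-ethynyl-2-[(2S,3S,6S)-2-[(tert-butyldiphenylsilyloxy)methyl]-6-methyl-1,6-bis(triethylsilyloxy)oct-7-en-3-yl]oxirane F3. PPTS/MeOH removes the primary silyl ether to give (2S,3S,6S)-2-[(tert-butyldiphenylsilyloxy)methyl]-3-[(2R)-2-ethynyloxiran-2-yl]-6-methyl-6-(triethylsilyloxy)oct-7-en-1-ol F4, which CSA cyclises (5-exo, inversion at the propargylic carbon) to [(2S,3S,4S)-4-[(tert-butyldiphenylsilyloxy)methyl]-2-ethynyl-3-[(3S)-3-methyl-3-(triethylsilyloxy)pent-4-en-1-yl]oxolan-2-yl]methanol F5. Acylation with palmitoyl chloride gives [(2S,3S,4S)-4-[(tert-butyldiphenylsilyloxy)methyl]-2-ethynyl-3-[(3S)-3-methyl-3-(triethylsilyloxy)pent-4-en-1-yl]oxolan-2-yl]methyl hexadecanoate F6. Hydrozirconation with Cp2Zr(H)Cl and iodinolysis with I2 turns the terminal alkyne into the (E)-vinyl iodide 30.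

Step 25 (nine-membered ring-closing metathesis). The strained ring may close slowly and give oligomers, and the epimeric carbinols may behave differently. The fallback changes the ring-closing substrate and the order of events; it sets out from 34 and comes back at ketone 36. Dess–Martin oxidation of 34 first gives the single allyl ketone [(2S,3S,4S)-4-(but-3-enoyl)-3-[(3S)-3-hydroxy-3-methylpent-4-en-1-yl]-2-[(E)-2-iodoethenyl]oxolan-2-yl]methyl hexadecanoate F7, which has an sp2 carbon in the tether. Its ring-closing metathesis with the second-generation Grubbs catalyst, in the presence of Ti(OiPr)4 to prevent carbonyl chelation of the ruthenium carbene, gives 36 directly.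

**Further compounds**

F1 | step 9 | (3S,6S)-6-methyl-3-(nitromethyl)-6-(triethylsilyloxy)oct-7-enal | C=C[C@@](C)(O[Si](CC)(CC)CC)CC[C@H](C[N+](=O)[O-])CC=O
F2 | step 9 | (2R,3S,6S)-2-(hydroxymethyl)-6-methyl-3-(nitromethyl)-6-(triethylsilyloxy)oct-7-enal | C=C[C@@](C)(O[Si](CC)(CC)CC)CC[C@H](C[N+](=O)[O-])[C@H](CO)C=O
F3 | step 19 | (2R)-2-ethynyl-2-[(2S,3S,6S)-2-[(tert-butyldiphenylsilyloxy)methyl]-6-methyl-1,6-bis(triethylsilyloxy)oct-7-en-3-yl]oxirane | C=C[C@@](C)(O[Si](CC)(CC)CC)CC[C@H]([C@@]1(C#C)CO1)[C@H](CO[Si](c1ccccc1)(c1ccccc1)C(C)(C)C)CO[Si](CC)(CC)CC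
F4 | step 19 | (2S,3S,6S)-2-[(tert-butyldiphenylsilyloxy)methyl]-3-[(2R)-2-ethynyloxiran-2-yl]-6-methyl-6-(triethylsilyloxy)oct-7-en-1-ol | C=C[C@@](C)(O[Si](CC)(CC)CC)CC[C@H]([C@@]1(C#C)CO1)[C@H](CO[Si](c1ccccc1)(c1ccccc1)C(C)(C)C)CO
F5 | step 19 | [(2S,3S,4S)-4-[(tert-butyldiphenylsilyloxy)methyl]-2-ethynyl-3-[(3S)-3-methyl-3-(triethylsilyloxy)pent-4-en-1-yl]oxolan-2-yl]methanol | C=C[C@@](C)(O[Si](CC)(CC)CC)CC[C@H]1[C@H](CO[Si](c2ccccc2)(c2ccccc2)C(C)(C)C)CO[C@@]1(C#C)CO
F6 | step 19 | [(2S,3S,4S)-4-[(tert-butyldiphenylsilyloxy)methyl]-2-ethynyl-3-[(3S)-3-methyl-3-(triethylsilyloxy)pent-4-en-1-yl]oxolan-2-yl]methyl hexadecanoate | C=C[C@@](C)(O[Si](CC)(CC)CC)CC[C@H]1[C@H](CO[Si](c2ccccc2)(c2ccccc2)C(C)(C)C)CO[C@@]1(C#C)COC(=O)CCCCCCCCCCCCCCC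
F7 | step 25 | [(2S,3S,4S)-4-(but-3-enoyl)-3-[(3S)-3-hydroxy-3-methylpent-4-en-1-yl]-2-[(E)-2-iodoethenyl]oxolan-2-yl]methyl hexadecanoate | C=C[C@@](C)(O)CC[C@H]1[C@H](C(=O)CC=C)CO[C@@]1(/C=C/I)COC(=O)CCCCCCCCCCCCCCC
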